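The route is built on a three-component disconnection at C7, the quaternary stereocentre of carbocyclic ring A. C7 bears a methyl group, the ketone carbons C6 and C8 and the oxygen of a doubly ortho-substituted aryl ester, which is what a Passerini reaction of a 1,2-diketone delivers. In step 4 a chiral phosphoric acid should unite butane-2,3-dione, bis-silylated orsellinic acid and a convertible aryl isocyanide, forging C7–C8 and, through the Mumm shift, the C7 O–acyl bond while setting 7R in one operation. Its precursors are the symmetric diketone, the protected acid and 2-nitrophenyl isocyanide. The anilide is then converted into a thioester, coupled with a kojic-acid-derived stannylpyranone (ring B), and ring A is closed on the pyranone carbonyl carbon.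

Key step: step 4

Remark: isochromene numbering is used (ring A = carbocycle C4a–C8a, ring B = pyran). The N-substituent of the isocyanide is a cleavable auxiliary. It is chosen as 2-nitrophenyl because a 2-nitroanilide can be turned into an N-acylbenzotriazole by reduction and diazotisation, which an α-acyloxy β-keto amide should tolerate and which needs no neighbouring amide to assist the activation.

Step 1
Reactants: 1 orsellinic acid
Product: 3 2,4-bis(tert-butyldimethylsilyloxy)-6-methylbenzoic acid, via silyl ester 2 (not isolated)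
Conditions: TBSCl (3.3 equiv), imidazole, DMF, rt; then AcOH, THF/H2O, rt
Reagents that add atoms: tert-butyldimethylsilyl chloride, CC(C)(C)[Si](C)(C)Cl
Why: Exhaustive silylation followed by selective hydrolysis of the far more labile silyl ester should free the acid while both aryl silyl ethers stay in place (silyl ether protection).

Step 2
Reactants: 4 2-nitroaniline
Product: 5 N-(2-nitrophenyl)formamide
Conditions: HCO2H, Ac2O, THF, 0 → 50 °C
Reagents that add atoms: formic acid, OC=O
Why: N-Formylation of the weakly nucleophilic aniline by the mixed anhydride formed in the flask is a standard formamide synthesis.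

Step 3
Reactants: 5 N-(2-nitrophenyl)formamide
Product: 6 2-nitrophenyl isocyanide
Conditions: POCl3, Et3N, CH2Cl2, −10 → 0 °C
Reagents that add atoms: none
Why: Dehydration of an N-aryl formamide with POCl3 and a tertiary amine is the standard isocyanide synthesis and should give a storable solid isocyanide.

Step 4
Reactants: 3 2,4-bis(tert-butyldimethylsilyloxy)-6-methylbenzoic acid; 7 butane-2,3-dione; 6 2-nitrophenyl isocyanide
Product: 9 (2R)-2-methyl-1-[(2-nitrophenyl)amino]-1,3-dioxobutan-2-yl 2,4-bis(tert-butyldimethylsilyloxy)-6-methylbenzoate, via acyl imidate 8 (not isolated)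
Conditions: TRIP [3,3'-bis(2,4,6-triisopropylphenyl)-1,1'-binaphthyl-2,2'-diyl hydrogen phosphate] (10 mol %; the enantiomer that gives the R ester 9, to be established on the first run), 7 (5 equiv), 6 (1.2 equiv), CHCl3 (0.5 M), 4 Å MS, −20 °C
Reagents that add atoms: none
Why: Proposed new method: the phosphoric acid should hydrogen-bond to one carbonyl of 7 and to acid 3, the isocyanide carbon adds to the activated ketone to give a nitrilium ion, the carboxylate adds to it to give imidate 8, and a Mumm 1,4-O→O acyl shift delivers the hindered tertiary ester intramolecularly; the closest known reactions are uncatalysed Passerini reactions of 1,2-diketones and phosphoric-acid-catalysed enantioselective Passerini reactions of aldehydes. No ring is closed. The new stereocentre C7 is under catalyst control: the chiral phosphate must steer the isocyanide to the Si face of the bound carbonyl (O > acetyl > methyl) so that 7R results. Only enantioface selectivity is needed because 7 is symmetric and its carbonyls are equivalent, and the neighbouring acetyl oxygen offers a second hydrogen-bond acceptor that distinguishes the acetyl from the methyl flank. Mono-addition should be secured by the excess of 7 and by the hindered ketone of 9, which is no longer activated as a 1,2-dicarbonyl.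

Step 5
Reactants: 9 (2R)-2-methyl-1-[(2-nitrophenyl)amino]-1,3-dioxobutan-2-yl 2,4-bis(tert-butyldimethylsilyloxy)-6-methylbenzoate
Product: 11 (2R)-1-(1H-benzotriazol-1-yl)-2-methyl-1,3-dioxobutan-2-yl 2,4-bis(tert-butyldimethylsilyloxy)-6-methylbenzoate, via aminoanilide 10 (not isolated)
Conditions: H2 (1 atm), Pd/C, EtOAc/AcOH, rt; filter; then isoamyl nitrite, 0 °C → rt
Reagents that add atoms: isoamyl nitrite, CC(C)CCON=O
Why: Nitro hydrogenation and diazotisation, with the diazonium ion trapped by the neighbouring anilide nitrogen, is the known conversion of a 2-nitroanilide into an N-acylbenzotriazole; the aminoanilide is diazotised at once so that condensation of the aniline with the hindered ketone should not compete, and C7 has no α-hydrogen to lose.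

Step 6
Reactants: 11 (2R)-1-(1H-benzotriazol-1-yl)-2-methyl-1,3-dioxobutan-2-yl 2,4-bis(tert-butyldimethylsilyloxy)-6-methylbenzoate
Product: 12 (2R)-2-methyl-1-[(4-methylphenyl)sulfanyl]-1,3-dioxobutan-2-yl 2,4-bis(tert-butyldimethylsilyloxy)-6-methylbenzoate
Conditions: 4-MeC6H4SH, Et3N, CH2Cl2, 0 °C → rt
Reagents that add atoms: 4-methylbenzenethiol, Cc1ccc(S)cc1
Why: Acyl substitution of an N-acylbenzotriazole by a thiolate (thioester synthesis from an acyl azolide) is mild enough to avoid retro-Claisen loss of the acetyl group and never passes through the decarboxylation-prone β-keto acid.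

Step 7
Reactants: 12 (2R)-2-methyl-1-[(4-methylphenyl)sulfanyl]-1,3-dioxobutan-2-yl 2,4-bis(tert-butyldimethylsilyloxy)-6-methylbenzoate
Product: 13 (2R)-3-(tert-butyldimethylsilyloxy)-2-methyl-1-[(4-methylphenyl)sulfanyl]-1-oxobut-3-en-2-yl 2,4-bis(tert-butyldimethylsilyloxy)-6-methylbenzoate
Conditions: TBSOTf, Et3N, CH2Cl2, 0 °C
Reagents that add atoms: tert-butyldimethylsilyl trifluoromethanesulfonate, CC(C)(C)[Si](C)(C)OS(=O)(=O)C(F)(F)F
Why: Soft enolisation (silyl enol ether formation) can only take place at the acetyl methyl group, the future C5, because C7 is quaternary and the thioester has no α-hydrogen.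

Step 8
Reactants: 14 kojic acid
Product: 15 6-(hydroxymethyl)-4-oxo-4H-pyran-3-yl trifluoromethanesulfonate
Conditions: PhNTf2, Et3N, DMF, 0 °C → rt
Reagents that add atoms: N-phenylbis(trifluoromethanesulfonimide), O=S(=O)(N(c1ccccc1)S(=O)(=O)C(F)(F)F)C(F)(F)F
Why: The acidic enolic hydroxyl is sulfonylated chemoselectively by the mild triflimide reagent (O-triflation), which leaves the primary alcohol alone, and this oxygen marks the carbon that becomes C8a.

Step 9
Reactants: 15 6-(hydroxymethyl)-4-oxo-4H-pyran-3-yl trifluoromethanesulfonate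
Product: 16 6-formyl-4-oxo-4H-pyran-3-yl trifluoromethanesulfonate
Conditions: Dess–Martin periodinane, NaHCO3, CH2Cl2, rt
Reagents that add atoms: none
Why: Dess–Martin oxidation of the primary heteroallylic alcohol to the aldehyde is mild enough for the enol triflate.

Step 10
Reactants: 16 6-formyl-4-oxo-4H-pyran-3-yl trifluoromethanesulfonate
Product: 17 4-oxo-6-[(E)-3-oxoprop-1-enyl]-4H-pyran-3-yl trifluoromethanesulfonate
Conditions: Ph3P=CHCHO (1.0 equiv), CH2Cl2, rt
Reagents that add atoms: (triphenylphosphoranylidene)acetaldehyde, O=CC=P(c1ccccc1)(c1ccccc1)c1ccccc1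
Why: Wittig olefination with the stabilised formylmethylene ylide is E-selective and should stop after one homologation because the heteroaryl aldehyde is far more electrophilic than the enal formed.

Step 11
Reactants: 17 4-oxo-6-[(E)-3-oxoprop-1-enyl]-4H-pyran-3-yl trifluoromethanesulfonate
Product: 18 6-[(E)-3,3-dimethoxyprop-1-enyl]-4-oxo-4H-pyran-3-yl trifluoromethanesulfonate
Conditions: HC(OMe)3, MeOH, PPTS (cat.), rt
Reagents that add atoms: trimethyl orthoformate, COC(OC)OC; methanol, CO
Why: Acid-catalysed acetalisation masks the enal for the coupling and ring-closure steps, while the vinylogous-ester carbonyl of the pyranone does not form a ketal.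

Step 12
Reactants: 18 6-[(E)-3,3-dimethoxyprop-1-enyl]-4-oxo-4H-pyran-3-yl trifluoromethanesulfonate
Product: 19 2-[(E)-3,3-dimethoxyprop-1-enyl]-5-(trimethylstannyl)-4H-pyran-4-one
Conditions: Me3SnSnMe3, Pd(PPh3)4 (cat.), LiCl, 1,4-dioxane, 90 °C
Reagents that add atoms: hexamethylditin, C[Sn](C)(C)[Sn](C)(C)C
Why: Palladium-catalysed stannylation of an enol triflate with a distannane (Stille-type metalation) places tin exactly on the carbon that becomes C8a.

Step 13
Reactants: 13 (2R)-3-(tert-butyldimethylsilyloxy)-2-methyl-1-[(4-methylphenyl)sulfanyl]-1-oxobut-3-en-2-yl 2,4-bis(tert-butyldimethylsilyloxy)-6-methylbenzoate; 19 2-[(E)-3,3-dimethoxyprop-1-enyl]-5-(trimethylstannyl)-4H-pyran-4-one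
Product: 20 (2R)-3-(tert-butyldimethylsilyloxy)-1-{6-[(E)-3,3-dimethoxyprop-1-enyl]-4-oxo-4H-pyran-3-yl}-2-methyl-1-oxobut-3-en-2-yl 2,4-bis(tert-butyldimethylsilyloxy)-6-methylbenzoate
Conditions: Pd2(dba)3 (cat.), P(2-furyl)3, CuO2PPh2 (1.5 equiv), THF, rt → 45 °C
Reagents that add atoms: none
Why: Liebeskind–Srogl coupling of a thioester with an organostannane forms the C8–C8a ketone bond under neutral, base-free conditions that the silyl enol ether, acetal, hindered aryl ester and quaternary C7 should tolerate.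

Step 14
Reactants: 20 (2R)-3-(tert-butyldimethylsilyloxy)-1-{6-[(E)-3,3-dimethoxyprop-1-enyl]-4-oxo-4H-pyran-3-yl}-2-methyl-1-oxobut-3-en-2-yl 2,4-bis(tert-butyldimethylsilyloxy)-6-methylbenzoate
Product: 23 (7R)-3-[(E)-3,3-dimethoxyprop-1-enyl]-7-methyl-6,8-dioxo-7,8-dihydro-6H-isochromen-7-yl 2,4-bis(tert-butyldimethylsilyloxy)-6-methylbenzoate, via methoxypyrylium triflate 21 (not isolated), via 4-methoxy-4H-pyran adduct 22 (not isolated)
Conditions: MeOTf, 2,6-di-tert-butyl-4-methylpyridine, CH2Cl2 (0.01 M), 0 °C → rt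
Reagents that add atoms: none
Why: O-Methylation of the pyranone gives a 4-methoxypyrylium ion whose C4a is attacked by the tethered silyl enol ether carbon C5 in a six-membered closure, and loss of the silyl group and methanol then gives the cross-conjugated ring A; this is the ipso-substitution at C4 by which 4-alkoxypyrylium salts condense with C–H acids to 4-alkylidene-4H-pyrans, here intramolecular and with a softer enol-type nucleophile, and C7 is not involved.

Step 15
Reactants: 23 (7R)-3-[(E)-3,3-dimethoxyprop-1-enyl]-7-methyl-6,8-dioxo-7,8-dihydro-6H-isochromen-7-yl 2,4-bis(tert-butyldimethylsilyloxy)-6-methylbenzoate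
Product: 24 (7R)-7-methyl-6,8-dioxo-3-[(E)-3-oxoprop-1-enyl]-7,8-dihydro-6H-isochromen-7-yl 2,4-dihydroxy-6-methylbenzoate (CNP0200982.1)
Conditions: 48% aq. HF, MeCN, 0 °C → rt
Reagents that add atoms: water, O
Why: Aqueous HF should cleave both aryl silyl ethers and hydrolyse the conjugated dimethyl acetal in one acidic operation (global deprotection) that the acid-stable bicyclic core, the hindered ester and the quaternary C7 survive, and it avoids basic fluoride.

Compound list
1 | orsellinic acid (2,4-dihydroxy-6-methylbenzoic acid) | Cc1cc(O)cc(O)c1C(=O)O | starting material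
2 | tert-butyldimethylsilyl 2,4-bis(tert-butyldimethylsilyloxy)-6-methylbenzoate | Cc1cc(O[Si](C)(C)C(C)(C)C)cc(O[Si](C)(C)C(C)(C)C)c1C(=O)O[Si](C)(C)C(C)(C)C | intermediate
3 | 2,4-bis(tert-butyldimethylsilyloxy)-6-methylbenzoic acid | Cc1cc(O[Si](C)(C)C(C)(C)C)cc(O[Si](C)(C)C(C)(C)C)c1C(=O)O | intermediate
4 | 2-nitroaniline | Nc1ccccc1[N+](=O)[O-] | starting material
5 | N-(2-nitrophenyl)formamide | O=CNc1ccccc1[N+](=O)[O-] | intermediate
6 | 2-nitrophenyl isocyanide (1-isocyano-2-nitrobenzene) | [C-]#[N+]c1ccccc1[N+](=O)[O-] | intermediate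
7 | butane-2,3-dione | CC(=O)C(C)=O | starting material
8 | O-aroyl imidate of 2-hydroxy-2-methyl-N-(2-nitrophenyl)-3-oxobutanimidic acid (quaternary carbon arranged as in 9) | Cc1cc(O[Si](C)(C)C(C)(C)C)cc(O[Si](C)(C)C(C)(C)C)c1C(=O)OC(=Nc1ccccc1[N+](=O)[O-])[C@@](O)(C)C(C)=O | intermediate
9 | (2R)-2-methyl-1-[(2-nitrophenyl)amino]-1,3-dioxobutan-2-yl 2,4-bis(tert-butyldimethylsilyloxy)-6-methylbenzoate | Cc1cc(O[Si](C)(C)C(C)(C)C)cc(O[Si](C)(C)C(C)(C)C)c1C(=O)O[C@](C(=O)Nc1ccccc1[N+](=O)[O-])(C)C(C)=O | intermediate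
10 | (2R)-1-[(2-aminophenyl)amino]-2-methyl-1,3-dioxobutan-2-yl 2,4-bis(tert-butyldimethylsilyloxy)-6-methylbenzoate | Cc1cc(O[Si](C)(C)C(C)(C)C)cc(O[Si](C)(C)C(C)(C)C)c1C(=O)O[C@](C(=O)Nc1ccccc1N)(C)C(C)=O | intermediate
11 | (2R)-1-(1H-benzotriazol-1-yl)-2-methyl-1,3-dioxobutan-2-yl 2,4-bis(tert-butyldimethylsilyloxy)-6-methylbenzoate | Cc1cc(O[Si](C)(C)C(C)(C)C)cc(O[Si](C)(C)C(C)(C)C)c1C(=O)O[C@](C(=O)n1nnc2ccccc21)(C)C(C)=O | intermediate
12 | (2R)-2-methyl-1-[(4-methylphenyl)sulfanyl]-1,3-dioxobutan-2-yl 2,4-bis(tert-butyldimethylsilyloxy)-6-methylbenzoate | Cc1cc(O[Si](C)(C)C(C)(C)C)cc(O[Si](C)(C)C(C)(C)C)c1C(=O)O[C@](C(=O)Sc1ccc(C)cc1)(C)C(C)=O | intermediate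
13 | (2R)-3-(tert-butyldimethylsilyloxy)-2-methyl-1-[(4-methylphenyl)sulfanyl]-1-oxobut-3-en-2-yl 2,4-bis(tert-butyldimethylsilyloxy)-6-methylbenzoate | Cc1cc(O[Si](C)(C)C(C)(C)C)cc(O[Si](C)(C)C(C)(C)C)c1C(=O)O[C@](C(=O)Sc1ccc(C)cc1)(C)C(=C)O[Si](C)(C)C(C)(C)C | intermediate
14 | kojic acid (5-hydroxy-2-(hydroxymethyl)-4H-pyran-4-one) | OCC1=CC(=O)C(O)=CO1 | starting material
15 | 6-(hydroxymethyl)-4-oxo-4H-pyran-3-yl trifluoromethanesulfonate | OCC1=CC(=O)C(OS(=O)(=O)C(F)(F)F)=CO1 | intermediate
16 | 6-formyl-4-oxo-4H-pyran-3-yl trifluoromethanesulfonate | O=CC1=CC(=O)C(OS(=O)(=O)C(F)(F)F)=CO1 | intermediate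
17 | 4-oxo-6-[(E)-3-oxoprop-1-enyl]-4H-pyran-3-yl trifluoromethanesulfonate | O=C/C=C/C1=CC(=O)C(OS(=O)(=O)C(F)(F)F)=CO1 | intermediate
18 | 6-[(E)-3,3-dimethoxyprop-1-enyl]-4-oxo-4H-pyran-3-yl trifluoromethanesulfonate | COC(OC)/C=C/C1=CC(=O)C(OS(=O)(=O)C(F)(F)F)=CO1 | intermediate
19 | 2-[(E)-3,3-dimethoxyprop-1-enyl]-5-(trimethylstannyl)-4H-pyran-4-one | COC(OC)/C=C/C1=CC(=O)C([Sn](C)(C)C)=CO1 | intermediate
20 | (2R)-3-(tert-butyldimethylsilyloxy)-1-{6-[(E)-3,3-dimethoxyprop-1-enyl]-4-oxo-4H-pyran-3-yl}-2-methyl-1-oxobut-3-en-2-yl 2,4-bis(tert-butyldimethylsilyloxy)-6-methylbenzoate | Cc1cc(O[Si](C)(C)C(C)(C)C)cc(O[Si](C)(C)C(C)(C)C)c1C(=O)O[C@](C(=O)C1=COC(/C=C/C(OC)OC)=CC1=O)(C)C(=C)O[Si](C)(C)C(C)(C)C | intermediate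
21 | 4-methoxypyrylium triflate of 20 (3-acyl-4-methoxy-6-[(E)-3,3-dimethoxyprop-1-enyl]pyrylium, C7 R) | Cc1cc(O[Si](C)(C)C(C)(C)C)cc(O[Si](C)(C)C(C)(C)C)c1C(=O)O[C@](C(=O)c1c[o+]c(/C=C/C(OC)OC)cc1OC)(C)C(=C)O[Si](C)(C)C(C)(C)C.[O-]S(=O)(=O)C(F)(F)F | intermediate
22 | (7R)-3-[(E)-3,3-dimethoxyprop-1-enyl]-4a-methoxy-7-methyl-6,8-dioxo-4a,5,7,8-tetrahydro-6H-isochromen-7-yl 2,4-bis(tert-butyldimethylsilyloxy)-6-methylbenzoate (either epimer at C4a) | Cc1cc(O[Si](C)(C)C(C)(C)C)cc(O[Si](C)(C)C(C)(C)C)c1C(=O)O[C@]1(C)C(=O)CC2(OC)C=C(/C=C/C(OC)OC)OC=C2C1=O | intermediate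
23 | (7R)-3-[(E)-3,3-dimethoxyprop-1-enyl]-7-methyl-6,8-dioxo-7,8-dihydro-6H-isochromen-7-yl 2,4-bis(tert-butyldimethylsilyloxy)-6-methylbenzoate | Cc1cc(O[Si](C)(C)C(C)(C)C)cc(O[Si](C)(C)C(C)(C)C)c1C(=O)O[C@]1(C)C(=O)C=C2C=C(/C=C/C(OC)OC)OC=C2C1=O | intermediate
24 | (7R)-7-methyl-6,8-dioxo-3-[(E)-3-oxoprop-1-enyl]-7,8-dihydro-6H-isochromen-7-yl 2,4-dihydroxy-6-methylbenzoate (CNP0200982.1) | Cc1cc(O)cc(O)c1C(=O)O[C@]1(C)C(=O)C=C2C=C(/C=C/C=O)OC=C2C1=O | target

Total step count: 15. Longest linear sequence: 9 steps (steps 2, 3, 4, 5, 6, 7, 13, 14, 15, counted from 2-nitroaniline). The orsellinic acid branch (steps 1, 4, 5, 6, 7, 13, 14, 15) and the kojic acid branch (steps 8 to 15) are 8 steps each.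

Steps most likely to fail

Step 4. The chiral phosphate may discriminate the two faces of the bound carbonyl poorly, an uncatalysed background reaction may erode the selectivity, or the electron-poor isocyanide may add too slowly at low temperature. The fallback uses known chemistry and sets out from 3, 6 and 7. These are combined without catalyst in concentrated CH2Cl2 at rt, an ordinary Passerini reaction of a 1,2-diketone, which should give the racemic adduct F1. Preparative chromatography on a chiral stationary phase should then deliver the R enantiomer, and the route is rejoined at 9.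

Step 14. The enol carbon may add to the unsubstituted pyrylium carbon C1 instead of C4a, which would be followed by opening of ring B, or O-methylation of the acyl-substituted pyranone may be too slow. The fallback sets out from 20 and closes ring A by carbonyl olefination, in which only addition to the carbonyl carbon C4a can collapse to an alkene. NBS in THF at −78 °C should convert the silyl enol ether into the α-bromo ketone F2. PPh3 in toluene should give the phosphonium bromide F3, and Et3N should liberate the keto-stabilised ylide F4 in the flask. Warming to 80–100 °C should then effect an intramolecular Wittig reaction on the pyranone carbonyl, and the route is rejoined at 23.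

Step 13. Acyl transfer from the neopentyl-type thioester may be slow, and the α-stannyl enone may undergo protodestannylation or homocoupling before it reacts. The fallback sets out from 13 and 18 and forms C8–C8a by carbonyl addition instead of acyl cross-coupling. Fukuyama reduction of 13 (Et3SiH, Pd/C, acetone) should give the aldehyde F5. Nozaki–Hiyama–Kishi coupling of F5 with enol triflate 18 (CrCl2, NiCl2 cat., DMF) should give the carbinol F6 as a mixture of epimers at C8. Dess–Martin oxidation removes that centre, and the route is rejoined at 20.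

Further compounds
F1 | step 4 | racemic 2-methyl-1-[(2-nitrophenyl)amino]-1,3-dioxobutan-2-yl 2,4-bis(tert-butyldimethylsilyloxy)-6-methylbenzoate | Cc1cc(O[Si](C)(C)C(C)(C)C)cc(O[Si](C)(C)C(C)(C)C)c1C(=O)OC(C(=O)Nc1ccccc1[N+](=O)[O-])(C)C(C)=O
F2 | step 14 | 4-bromo-1-{6-[(E)-3,3-dimethoxyprop-1-enyl]-4-oxo-4H-pyran-3-yl}-2-methyl-1,3-dioxobutan-2-yl 2,4-bis(tert-butyldimethylsilyloxy)-6-methylbenzoate (quaternary carbon arranged as in 20) | Cc1cc(O[Si](C)(C)C(C)(C)C)cc(O[Si](C)(C)C(C)(C)C)c1C(=O)O[C@](C(=O)C1=COC(/C=C/C(OC)OC)=CC1=O)(C)C(=O)CBr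
F3 | step 14 | triphenylphosphonium bromide derived from F2 (quaternary carbon arranged as in 20) | Cc1cc(O[Si](C)(C)C(C)(C)C)cc(O[Si](C)(C)C(C)(C)C)c1C(=O)O[C@](C(=O)C1=COC(/C=C/C(OC)OC)=CC1=O)(C)C(=O)C[P+](c1ccccc1)(c1ccccc1)c1ccccc1.[Br-]
F4 | step 14 | keto-stabilised triphenylphosphonium ylide derived from F3 (quaternary carbon arranged as in 20) | Cc1cc(O[Si](C)(C)C(C)(C)C)cc(O[Si](C)(C)C(C)(C)C)c1C(=O)O[C@](C(=O)C1=COC(/C=C/C(OC)OC)=CC1=O)(C)C(=O)C=P(c1ccccc1)(c1ccccc1)c1ccccc1
F5 | step 13 | (2R)-3-(tert-butyldimethylsilyloxy)-2-methyl-1-oxobut-3-en-2-yl 2,4-bis(tert-butyldimethylsilyloxy)-6-methylbenzoate | Cc1cc(O[Si](C)(C)C(C)(C)C)cc(O[Si](C)(C)C(C)(C)C)c1C(=O)O[C@](C=O)(C)C(=C)O[Si](C)(C)C(C)(C)C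
F6 | step 13 | 3-(tert-butyldimethylsilyloxy)-1-{6-[(E)-3,3-dimethoxyprop-1-enyl]-4-oxo-4H-pyran-3-yl}-1-hydroxy-2-methylbut-3-en-2-yl 2,4-bis(tert-butyldimethylsilyloxy)-6-methylbenzoate (quaternary carbon arranged as in 20, carbinol carbon as epimer mixture) | Cc1cc(O[Si](C)(C)C(C)(C)C)cc(O[Si](C)(C)C(C)(C)C)c1C(=O)O[C@](C(O)C1=COC(/C=C/C(OC)OC)=CC1=O)(C)C(=C)O[Si](C)(C)C(C)(C)C
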